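**Retrosynthetic overview**

1. The side chain is numbered from the benzylic carbon (C1) to the quaternary ring carbon (C11). The phenol is unmasked last; before that the C3–C4 bond (methyl-bearing alkene carbon to the CH2 next to the chain ketone) joins an aryl but-2-yne to a bromomethyl enone that already carries the pyranone.
2. Enabling feature: C4 is the methylene between the C5 ketone and the C2=C3 trisubstituted alkene. As a ketone α-carbon it can be charged as a C–Br bond (an α-keto radical at nickel) instead of an enolate, while C2=C3 with its methyl group is the syn H–Zr adduct of a methyl-capped alkyne. Two natively nucleophilic carbons are thus united by polarity reversal at C4, and the (E)-alkene and the skipped enone arise in the same operation.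
3. Bromomethyl (Z)-enone: α'-bromination of a methyl ketone made by B-alkyl Suzuki coupling of an allyl pyranone with (Z)-4-iodopent-3-en-2-one.
4. Pyranone: O–CMe2 bond by 6-endo selenoetherification of an α'-hydroxy prenyl ketone, ring alkene by selenoxide elimination; the quaternary (R) carbon comes from (S)-lactic acid by Seebach alkylation.
5. Ring order: the benzene ring is bought (2,6-dimethylhydroquinone, then silylation, O-methylation, benzylic bromination, propynylation); the 2H-pyran-3(6H)-one ring is the only ring made (steps 6 and 7); the key step closes no ring.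

Key step: step 15

**Route**

Step 1
Reactants: 1 (S)-lactic acid
Product: 2 (2S,5S)-2-tert-butyl-5-methyl-1,3-dioxolan-4-one
Conditions: pivalaldehyde, p-TsOH·H2O (cat.), H2SO4 (cat.), pentane, reflux, Dean–Stark; recrystallisation, pentane, −78 °C
Reagents that add atoms: pivalaldehyde, CC(C)(C)C=O
Why: Acid-catalysed acetalisation of the α-hydroxy acid (first stage of the self-regeneration-of-stereocentres protocol): the methyl-bearing ring carbon keeps the (S) configuration of lactic acid and the new acetal carbon is set cis to it under thermodynamic control, the cis isomer being purified by crystallisation.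

Step 2
Reactants: 2 (2S,5S)-2-tert-butyl-5-methyl-1,3-dioxolan-4-one
Product: 4 (2S,5R)-2-tert-butyl-5-methyl-5-(prop-2-en-1-yl)-1,3-dioxolan-4-one, via lithium enolate 3 (not isolated)
Conditions: LiN(iPr)2, THF, −78 °C; allyl bromide, −78 to −30 °C
Reagents that add atoms: allyl bromide, C=CCBr
Why: Diastereoselective enolate alkylation (Seebach alkylation): the tert-butyl group on the acetal carbon blocks one face of the planar lithium enolate, so allyl bromide enters trans to it and the quaternary carbon forms with net retention, which fixes the (R) centre of the future pyranone.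

Step 3
Reactants: 5 1-bromo-3-methylbut-2-ene (prenyl bromide)
Product: 6 [(3-methylbut-2-en-1-yl)sulfonyl]benzene (prenyl phenyl sulfone)
Conditions: PhSO2Na, DMF, 25 °C
Reagents that add atoms: sodium benzenesulfinate, [Na+].[O-]S(=O)c1ccccc1
Why: SN2 S-alkylation of the sulfinate at sulfur by the primary allylic bromide gives the sulfone; no stereocentre is involved.

Step 4
Reactants: 6 [(3-methylbut-2-en-1-yl)sulfonyl]benzene, 4 (2S,5R)-2-tert-butyl-5-methyl-5-(prop-2-en-1-yl)-1,3-dioxolan-4-one
Product: 8 (4R)-4-hydroxy-4,8-dimethyl-6-(phenylsulfonyl)nona-1,7-dien-5-one, via lithiated sulfone 7 (not isolated)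
Conditions: 6 (2.2 equiv), n-BuLi (2.2 equiv), THF, −78 °C; then 4, −78 to 0 °C; aq. NH4Cl
Reagents that add atoms: none
Why: Claisen-type C-acylation of the α-lithiated allyl sulfone, which reacts at the carbon next to sulfur, by the acetal-activated lactone carbonyl: the tetrahedral intermediate opens, pivalaldehyde is lost, and the second equivalent of anion stores the β-keto sulfone as its enolate so that no second addition occurs; the quaternary centre is untouched and the new sulfonyl-bearing centre, formed as a mixture, is removed in step 5.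

Step 5
Reactants: 8 (4R)-4-hydroxy-4,8-dimethyl-6-(phenylsulfonyl)nona-1,7-dien-5-one
Product: 9 (4R)-4-hydroxy-4,8-dimethylnona-1,7-dien-5-one
Conditions: SmI2 (2.2 equiv), THF/MeOH, −78 °C
Reagents that add atoms: none
Why: Reductive desulfonylation of the β-keto sulfone by single-electron transfer from divalent samarium: C–S cleavage gives a samarium dienolate that methanol protonates kinetically at the α-carbon, which keeps the trisubstituted alkene out of conjugation.

Step 6
Reactants: 9 (4R)-4-hydroxy-4,8-dimethylnona-1,7-dien-5-one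
Product: 10 (2R)-2,6,6-trimethyl-5-(phenylselanyl)-2-(prop-2-en-1-yl)oxan-3-one
Conditions: N-(phenylselanyl)phthalimide, camphorsulfonic acid (10 mol %), CH2Cl2, −78 to 25 °C
Reagents that add atoms: N-(phenylselanyl)phthalimide, O=C1N([Se]c2ccccc2)C(=O)c2ccccc12
Why: Electrophilic selenoetherification: the seleniranium ion formed on the electron-rich trisubstituted alkene is opened by the tertiary hydroxyl at the dimethyl-substituted carbon (Markovnikov, 6-endo), the acid allowing any 5-exo adduct to revert and funnel to the oxanone; the selenium-bearing centre forms as a mixture that step 7 erases.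

Step 7
Reactants: 10 (2R)-2,6,6-trimethyl-5-(phenylselanyl)-2-(prop-2-en-1-yl)oxan-3-one
Product: 12 (2R)-2,6,6-trimethyl-2-(prop-2-en-1-yl)-2H-pyran-3(6H)-one, via selenoxide 11 (not isolated)
Conditions: 30% H2O2, pyridine, CH2Cl2, 0 to 25 °C
Reagents that add atoms: none
Why: Selenide oxidation and selenoxide syn-elimination: the only β-hydrogens are on the CH2 next to the ketone, so the alkene can form only in conjugation with the carbonyl, which completes the 2H-pyran-3(6H)-one.

Step 8
Reactants: 13 pent-3-yn-2-one
Product: 14 (3Z)-4-iodopent-3-en-2-one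
Conditions: NaI, AcOH, 25 °C
Reagents that add atoms: sodium iodide, [Na+].[I-]
Why: Conjugate anti-hydroiodination of the ynone (iodide adds to the β-carbon and the allenol is protonated on the opposite side) should give the (Z)-β-iodo enone under kinetic control.

Step 9
Reactants: 12 (2R)-2,6,6-trimethyl-2-(prop-2-en-1-yl)-2H-pyran-3(6H)-one, 14 (3Z)-4-iodopent-3-en-2-one
Product: 16 (2R)-2,6,6-trimethyl-2-[(4Z)-4-methyl-6-oxohept-4-en-1-yl]-2H-pyran-3(6H)-one, via alkyl-9-BBN borane 15 (not isolated)
Conditions: 9-BBN, THF, 0 to 25 °C; then 14, Pd(dppf)Cl2 (5 mol %), AsPh3, K3PO4 (3 M aq.), DMF, 25 °C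
Reagents that add atoms: none
Why: Anti-Markovnikov hydroboration of the terminal alkene by 9-BBN, which should be much faster than reduction of the hindered ring ketone, then B-alkyl Suzuki–Miyaura coupling, in which oxidative addition and reductive elimination retain the geometry of the iodoalkene and so deliver the (Z)-enone.

Step 10
Reactants: 16 (2R)-2,6,6-trimethyl-2-[(4Z)-4-methyl-6-oxohept-4-en-1-yl]-2H-pyran-3(6H)-one
Product: 18 (2R)-2-[(4Z)-7-bromo-4-methyl-6-oxohept-4-en-1-yl]-2,6,6-trimethyl-2H-pyran-3(6H)-one, via trimethylsilyl dienol ether 17 (not isolated)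
Conditions: LiN(SiMe3)2, Me3SiCl, THF, −78 °C; then NBS, NaHCO3, THF, −78 to 0 °C
Reagents that add atoms: N-bromosuccinimide, BrN1C(=O)CCC1=O
Why: Kinetic α'-deprotonation of the methyl ketone with in situ silylation gives the cross-conjugated silyl dienol ether, which N-bromosuccinimide brominates at its terminal CH2 (electrophilic α-halogenation of a silyl enol ether); the pyranone has no enolisable hydrogen and the (Z)-alkene is not touched.

Step 11
Reactants: 19 2,6-dimethylbenzene-1,4-diol
Product: 20 4-{[tert-butyl(dimethyl)silyl]oxy}-2,6-dimethylphenol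
Conditions: TBSCl (1.05 equiv), imidazole, DMF, 0 °C
Reagents that add atoms: tert-butyldimethylsilyl chloride, CC(C)(C)[Si](C)(C)Cl
Why: Selective O-silylation: the hydroxyl flanked by two methyl groups is far more hindered, so the silyl chloride reacts at the other one.

Step 12
Reactants: 20 4-{[tert-butyl(dimethyl)silyl]oxy}-2,6-dimethylphenol
Product: 21 tert-butyl(4-methoxy-3,5-dimethylphenoxy)dimethylsilane
Conditions: MeI, K2CO3, acetone, reflux
Reagents that add atoms: iodomethane, CI
Why: Williamson O-methylation of the remaining hindered phenol under anhydrous conditions that leave the aryl silyl ether in place.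

Step 13
Reactants: 21 tert-butyl(4-methoxy-3,5-dimethylphenoxy)dimethylsilane
Product: 22 [3-(bromomethyl)-4-methoxy-5-methylphenoxy](tert-butyl)dimethylsilane
Conditions: NBS (1.0 equiv), AIBN (5 mol %), PhCF3, 80 °C
Reagents that add atoms: N-bromosuccinimide, BrN1C(=O)CCC1=O
Why: Wohl–Ziegler radical bromination: the two aryl methyl groups are equivalent, so one equivalent of reagent in a non-polar solvent should give mainly the mono(bromomethyl) compound, the radical chain being favoured over ring bromination.

Step 14
Reactants: 22 [3-(bromomethyl)-4-methoxy-5-methylphenoxy](tert-butyl)dimethylsilane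
Product: 23 [3-(but-2-yn-1-yl)-4-methoxy-5-methylphenoxy](tert-butyl)dimethylsilane
Conditions: 1-propynylmagnesium bromide, CuBr·SMe2 (5 mol %), THF, 0 to 50 °C
Reagents that add atoms: 1-propynylmagnesium bromide, CC#C[Mg]Br
Why: Copper-catalysed sp–sp3 coupling of an alkynyl Grignard reagent with a benzylic bromide installs the but-2-ynyl group without base-induced alkyne-to-allene isomerisation.

Step 15
Reactants: 23 [3-(but-2-yn-1-yl)-4-methoxy-5-methylphenoxy](tert-butyl)dimethylsilane, 18 (2R)-2-[(4Z)-7-bromo-4-methyl-6-oxohept-4-en-1-yl]-2,6,6-trimethyl-2H-pyran-3(6H)-one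
Product: 25 (2R)-2-[(4Z,8E)-10-(5-{[tert-butyl(dimethyl)silyl]oxy}-2-methoxy-3-methylphenyl)-4,8-dimethyl-6-oxodeca-4,8-dien-1-yl]-2,6,6-trimethyl-2H-pyran-3(6H)-one, via alkenylzirconocene chloride 24 (not isolated)
Conditions: Cp2Zr(H)Cl (1.05 equiv per 23), THF, 25 to 40 °C, then a little more 23 to consume residual Zr–H; then 18, NiCl2·glyme (5 mol %), 2,2'-isopropylidenebis[(4S)-4-phenyl-2-oxazoline] (6 mol %), DME/THF, 10 °C
Reagents that add atoms: none
Why: Schwartz hydrozirconation adds H and Zr syn across the alkyne and, after equilibration, should place zirconium on the less hindered methyl-bearing carbon to give the (E)-alkenylzirconocene 24. The divalent nickel precatalyst is reduced by 24 to a low-valent bis(oxazoline)nickel species that abstracts bromine from 18 to give the α-keto radical at the CH2 carbon; the alkenyl group passes from zirconium to nickel with retention, the radical is captured, and reductive elimination from trivalent nickel forms the vinyl–CH2 bond. The closest known reaction type is the nickel-catalysed Negishi-type alkenylation of α-bromo ketones with alkenylzirconocene chlorides, run without base; the chirality of the ligand plays no role here. No ring is closed and no stereocentre is formed; the (E) geometry of the new trisubstituted alkene follows from the syn H–Zr addition and the stereoretentive transmetalation and reductive elimination. The step needs regioselectivity in the H–Zr addition (secured by the size difference between methyl and the ortho-methoxybenzyl group) and chemoselectivity for the C–Br bond over the two enones (secured by fast halogen abstraction at the activated α-bromo ketone and by the hindered β-carbons of both enones). It also needs the skipped β,γ-alkene and the (Z)-enone to survive, which the neutral conditions at 10 °C should secure.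

Step 16
Reactants: 25 (2R)-2-[(4Z,8E)-10-(5-{[tert-butyl(dimethyl)silyl]oxy}-2-methoxy-3-methylphenyl)-4,8-dimethyl-6-oxodeca-4,8-dien-1-yl]-2,6,6-trimethyl-2H-pyran-3(6H)-one
Product: 26 (2R)-2-[(4Z,8E)-10-(5-hydroxy-2-methoxy-3-methylphenyl)-4,8-dimethyl-6-oxodeca-4,8-dien-1-yl]-2,6,6-trimethyl-2H-pyran-3(6H)-one (CNP0160516.2)
Conditions: HF·pyridine, pyridine, THF, 0 °C
Reagents that add atoms: none
Why: Fluoride-induced cleavage of the aryl silyl ether under buffered, weakly acidic conditions, chosen so that neither the skipped alkene nor the (Z)-enone is isomerised.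

**Compound list**

1 | (S)-lactic acid | C[C@H](O)C(=O)O | starting material
2 | (2S,5S)-2-tert-butyl-5-methyl-1,3-dioxolan-4-one | C[C@@H]1O[C@H](C(C)(C)C)OC1=O | intermediate
3 | lithium enolate of 2, lithium (2S)-2-tert-butyl-5-methyl-1,3-dioxol-4-olate | CC1=C(O[Li])O[C@@H](C(C)(C)C)O1 | intermediate
4 | (2S,5R)-2-tert-butyl-5-methyl-5-(prop-2-en-1-yl)-1,3-dioxolan-4-one | C[C@]1(CC=C)O[C@H](C(C)(C)C)OC1=O | intermediate
5 | 1-bromo-3-methylbut-2-ene (prenyl bromide) | CC(C)=CCBr | starting material
6 | [(3-methylbut-2-en-1-yl)sulfonyl]benzene | CC(C)=CCS(=O)(=O)c1ccccc1 | intermediate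
7 | [(1-lithio-3-methylbut-2-en-1-yl)sulfonyl]benzene | CC(C)=CC([Li])S(=O)(=O)c1ccccc1 | intermediate
8 | (4R)-4-hydroxy-4,8-dimethyl-6-(phenylsulfonyl)nona-1,7-dien-5-one (both C6 epimers) | C=CC[C@@](C)(O)C(=O)C(C=C(C)C)S(=O)(=O)c1ccccc1 | intermediate
9 | (4R)-4-hydroxy-4,8-dimethylnona-1,7-dien-5-one | C=CC[C@@](C)(O)C(=O)CC=C(C)C | intermediate
10 | (2R)-2,6,6-trimethyl-5-(phenylselanyl)-2-(prop-2-en-1-yl)oxan-3-one (both C5 epimers) | C=CC[C@@]1(C)OC(C)(C)C([Se]c2ccccc2)CC1=O | intermediate
11 | (2R)-2,6,6-trimethyl-5-(phenylseleninyl)-2-(prop-2-en-1-yl)oxan-3-one | C=CC[C@@]1(C)OC(C)(C)C([Se](=O)c2ccccc2)CC1=O | intermediate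
12 | (2R)-2,6,6-trimethyl-2-(prop-2-en-1-yl)-2H-pyran-3(6H)-one | C=CC[C@@]1(C)OC(C)(C)C=CC1=O | intermediate
13 | pent-3-yn-2-one | CC#CC(C)=O | starting material
14 | (3Z)-4-iodopent-3-en-2-one | CC(=O)/C=C(/C)I | intermediate
15 | (2R)-2-[3-(9-borabicyclo[3.3.1]nonan-9-yl)propyl]-2,6,6-trimethyl-2H-pyran-3(6H)-one | C1CC2CCCC(C1)B2CCC[C@@]1(C)OC(C)(C)C=CC1=O | intermediate
16 | (2R)-2,6,6-trimethyl-2-[(4Z)-4-methyl-6-oxohept-4-en-1-yl]-2H-pyran-3(6H)-one | CC(=O)/C=C(/C)CCC[C@@]1(C)OC(C)(C)C=CC1=O | intermediate
17 | (2R)-2,6,6-trimethyl-2-{(4Z)-4-methyl-6-[(trimethylsilyl)oxy]hepta-4,6-dien-1-yl}-2H-pyran-3(6H)-one | C=C(O[Si](C)(C)C)/C=C(/C)CCC[C@@]1(C)OC(C)(C)C=CC1=O | intermediate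
18 | (2R)-2-[(4Z)-7-bromo-4-methyl-6-oxohept-4-en-1-yl]-2,6,6-trimethyl-2H-pyran-3(6H)-one | BrCC(=O)/C=C(/C)CCC[C@@]1(C)OC(C)(C)C=CC1=O | intermediate
19 | 2,6-dimethylbenzene-1,4-diol | Cc1cc(O)cc(C)c1O | starting material
20 | 4-{[tert-butyl(dimethyl)silyl]oxy}-2,6-dimethylphenol | Cc1cc(O[Si](C)(C)C(C)(C)C)cc(C)c1O | intermediate
21 | tert-butyl(4-methoxy-3,5-dimethylphenoxy)dimethylsilane | COc1c(C)cc(O[Si](C)(C)C(C)(C)C)cc1C | intermediate
22 | [3-(bromomethyl)-4-methoxy-5-methylphenoxy](tert-butyl)dimethylsilane | COc1c(C)cc(O[Si](C)(C)C(C)(C)C)cc1CBr | intermediate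
23 | [3-(but-2-yn-1-yl)-4-methoxy-5-methylphenoxy](tert-butyl)dimethylsilane | COc1c(C)cc(O[Si](C)(C)C(C)(C)C)cc1CC#CC | intermediate
24 | [(2E)-4-(5-{[tert-butyl(dimethyl)silyl]oxy}-2-methoxy-3-methylphenyl)but-2-en-2-yl]chloridobis(cyclopentadienyl)zirconium | COc1c(C)cc(O[Si](C)(C)C(C)(C)C)cc1C/C=C(\C)[Zr](Cl)(C1C=CC=C1)C1C=CC=C1 | intermediate
25 | (2R)-2-[(4Z,8E)-10-(5-{[tert-butyl(dimethyl)silyl]oxy}-2-methoxy-3-methylphenyl)-4,8-dimethyl-6-oxodeca-4,8-dien-1-yl]-2,6,6-trimethyl-2H-pyran-3(6H)-one | COc1c(C)cc(O[Si](C)(C)C(C)(C)C)cc1C/C=C(\C)CC(=O)/C=C(/C)CCC[C@@]1(C)OC(C)(C)C=CC1=O | intermediate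
26 | (2R)-2-[(4Z,8E)-10-(5-hydroxy-2-methoxy-3-methylphenyl)-4,8-dimethyl-6-oxodeca-4,8-dien-1-yl]-2,6,6-trimethyl-2H-pyran-3(6H)-one | COc1c(C)cc(O)cc1C/C=C(\C)CC(=O)/C=C(/C)CCC[C@@]1(C)OC(C)(C)C=CC1=O | target

**Step count and risks**

Total steps: 16. Longest linear sequence: 10 steps (1, 2, 4, 5, 6, 7, 9, 10, 15, 16).

Steps most likely to fail:

1. Step 15 (key coupling). The H–Zr addition may show poor regiocontrol, with zirconium ending on the benzyl-side carbon. Residual Zr–H may reduce a ketone. Alkenyl transfer from zirconium to nickel may be slow for this α-methyl-substituted alkenyl group, so that reductive debromination, radical dimerisation or nickel-mediated conjugate addition to the ring enone take over. Fallback, setting out from 23 and 16 and coming back at 25: H–Zr addition to 23 followed by iodinolysis (Cp2Zr(H)Cl, then I2) should give tert-butyl{3-[(2E)-3-iodobut-2-en-1-yl]-4-methoxy-5-methylphenoxy}dimethylsilane F1, a stable compound from which a minor regioisomer can be removed by chromatography. Ketone 16 is converted into the silyl dienol ether 17 as in the first half of step 10 and isolated by non-aqueous work-up. Bu3SnF then turns 17 into the tin enolate, which is alkenylated by F1 under palladium catalysis (PdCl2[P(o-tolyl)3]2, toluene, 80 °C; oxidative addition to zerovalent palladium, transmetalation of the tin enolate, reductive elimination) to give 25. This is the natural-polarity alternative (enolate plus alkenyl halide) and needs neither the bromoketone nor nickel.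

2. Step 10 (α'-bromination). Deprotonation may occur at the γ-positions of the (Z)-enone instead of the methyl group, which would erode the alkene geometry and misplace the bromine; over-bromination is also possible. Fallback, setting out from 12 and coming back at 18, builds the bromomethyl ketone without any enolate. The borane 15 (from 12 as in step 9) is coupled under the same Suzuki–Miyaura conditions, with extra K3PO4, with (2Z)-3-iodobut-2-enoic acid F2 (from but-2-ynoic acid, NaI, AcOH) to give (2Z)-3-methyl-6-[(2R)-2,6,6-trimethyl-3-oxo-3,6-dihydro-2H-pyran-2-yl]hex-2-enoic acid F3. Oxalyl chloride with catalytic DMF (CH2Cl2, 0 °C) should give (2Z)-3-methyl-6-[(2R)-2,6,6-trimethyl-3-oxo-3,6-dihydro-2H-pyran-2-yl]hex-2-enoyl chloride F4. Diazomethane (Et2O, 0 °C, short contact) acylates to (2R)-2-[(4Z)-7-diazo-4-methyl-6-oxohept-4-en-1-yl]-2,6,6-trimethyl-2H-pyran-3(6H)-one F5 (Arndt–Eistert-type diazoketone formation), and 48% HBr at 0 °C converts F5 into 18.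

3. Step 6 (selenoetherification). The hydroxyl may attack the secondary carbon of the seleniranium ion (5-exo), equilibration to the 6-endo ether may be incomplete, or the acid may move the β,γ-alkene into conjugation before cyclisation. Fallback, setting out from 9 and coming back at 12: Wacker-type oxidative cyclisation (PdCl2(MeCN)2 10 mol %, p-benzoquinone, THF, 25 °C). Oxypalladation by the tertiary hydroxyl at the dimethyl-substituted alkene carbon (Markovnikov, 6-endo) and β-hydride elimination toward the CH2 next to the ketone should give 12 in one operation, replacing steps 6 and 7; this fallback makes no new compound (F0).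

**Further compounds**

F1 | step 15 | tert-butyl{3-[(2E)-3-iodobut-2-en-1-yl]-4-methoxy-5-methylphenoxy}dimethylsilane | COc1c(C)cc(O[Si](C)(C)C(C)(C)C)cc1C/C=C(\C)I
F2 | step 10 | (2Z)-3-iodobut-2-enoic acid | OC(=O)/C=C(/C)I
F3 | step 10 | (2Z)-3-methyl-6-[(2R)-2,6,6-trimethyl-3-oxo-3,6-dihydro-2H-pyran-2-yl]hex-2-enoic acid | OC(=O)/C=C(/C)CCC[C@@]1(C)OC(C)(C)C=CC1=O
F4 | step 10 | (2Z)-3-methyl-6-[(2R)-2,6,6-trimethyl-3-oxo-3,6-dihydro-2H-pyran-2-yl]hex-2-enoyl chloride | ClC(=O)/C=C(/C)CCC[C@@]1(C)OC(C)(C)C=CC1=O
F5 | step 10 | (2R)-2-[(4Z)-7-diazo-4-methyl-6-oxohept-4-en-1-yl]-2,6,6-trimethyl-2H-pyran-3(6H)-one | [N-]=[N+]=CC(=O)/C=C(/C)CCC[C@@]1(C)OC(C)(C)C=CC1=O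
F0 | step 6 | none | none
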